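Atom numbering used throughout: ring C1 (methyl-bearing epoxide carbon), C2 (ketone), C3 (angeloyloxy carbon), C4 (carbon bearing the side chain), C5 (CH2), C6 (epoxide CH); side chain C7(=C14H2)–C8(OAc)–C9H2–C10H=C11Me2.

## Analysis of the target

The target 23 is a 7-oxabicyclo[4.1.0]heptan-2-one: a cyclohexanone whose C1–C6 bond carries an epoxide, with a methyl group on C1, an angelate [(Z)-2-methylbut-2-enoate] on C3 and the only carbon branch on C4. That branch holds a 1,1-disubstituted alkene (C7=C14), an acetoxy carbon (C8) and a prenyl terminus (C10=C11). There are five stereocentres, 1S,3S,4S,6S in the ring and 8S in the chain. The C3 oxygen is trans to the C4 side chain, and the epoxide oxygen lies on the same face as the side chain, opposite to the C3 oxygen. C8 is insulated from the ring by the sp2 carbon C7, so it cannot be set by relay from the ring and needs its own control element. The sensitive groups are: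
- the angelate (isomerisation to the tiglate, conjugate addition);
- the α,β-epoxy ketone (bases, nucleophiles, reductants);
- the C3–H flanked by ketone and acyloxy group (epimerisation);
- the allylic acetate at C8 and the electron-rich C10=C11 alkene.

The difficulty is threefold: three contiguous functionalised ring carbons (C2–C4) next to an epoxide on the more hindered face, three oxygen functions to tell apart (C2 ketone, C3 angelate, C8 acetate), and one alkene out of three to epoxidise. The strategy rests on reading the ring as a 2-methylcyclohex-2-enone (C2 carbonyl, C1=C6 alkene) that has been oxidised at C3 and across C1/C6 and carries a single carbon substituent at C4. C4–C5–C6 then map onto the β-, α- and carbonyl carbons of an enal, and C3–C2–C1(–CH3) onto the β-keto ester of an ethyl ketone.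

## Retrosynthetic reasoning

**C3–O acyl bond (23 ⇒ 22).** The angeloyl group is removed first, because it is the most fragile function and should meet no further reagent. The forward step must acylate a hindered α-hydroxy ketone without Z→E isomerisation of the acyl unit.

**C2 ketone and C3 silyl ether (22 ⇒ 21 ⇒ 20).** The C3 hydroxyl is traced back to a silyl ether and the C2 ketone to a secondary alcohol. The alcohol is not a detour for its own sake: an α-hydroxyl at C2 is the handle that places the epoxide on the hindered face.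

**Epoxide C–O bonds (20 ⇒ 19).** The epoxide is taken off to the C1=C6 alkene of allylic alcohol 19. This is done late, when C8 is already an acetate, so that the C2 hydroxyl is the only free directing group in a molecule with three alkenes. The forward reaction has to deliver oxygen syn to that hydroxyl and leave C7=C14 and C10=C11 alone.

**Protecting groups and acetate (19 ⇒ 18 ⇒ 17).** Two silyl ethers of different lability keep C2–O and C3–O distinguishable (triethylsilyl at C2, tert-butyldimethylsilyl at C3). The C8 acetate goes on while both are in place.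

**C7–C8 bond (17 ⇒ 14 + 16).** A 1,1-disubstituted alkene next to a carbinol is the mark of a 2-metalloalkene adding to an aldehyde. Cutting here splits off the whole prenyl-bearing part as the small aldehyde 16 (one step from alcohol 15) and lets C8 be set by a chiral ligand on the metal. An alkenylchromium species is chosen because it tolerates silyl ethers and adds only to aldehydes.

**Alkenyl triflate from the ester (14 ⇒ 13 ⇒ 12 ⇒ 11).** The alkenyl triflate comes from the kinetic enolate of methyl ketone 13, and that from ester 11 through Weinreb amide 12. C7 therefore enters the synthesis as a carboxyl carbon. This avoids the strongly acidic iodide sources that a 2-iodoalkene made from an alkyne would require in the presence of two silyl ethers.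

**C2 and C3 oxygens (11 ⇒ 10 ⇒ 9 ⇒ 8 ⇒ 6 ⇒ 5).** The C2 hydroxyl arises by 1,2-reduction of enone 9 and the C3 oxygen by oxidation of silyl dienol ether 6 of enone 5. Both new centres are relayed from C4: the oxidant comes anti to the C4 ester, and the hydride comes along the axial path.

**Ring (5 ⇒ 1 + 2).** Cutting C3–C4 and C1=C6 opens the ring to enal 1 and keto ester 2, both purchasable. C4 is the only stereocentre to be made, and it is made by a chiral amine catalyst; the tert-butyl ester of 2 activates C3 and is lost in the same flask. This is the step on which everything else depends, and it stands at the very start.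

## Alternatives that were turned down

**Alternative 1: ring and epoxide closed together by a sulfonium ylide.** The C1–C6 bond and the C6–O bond are cut together. The precursor is the acyclic methyl ketone A1, with a diphenylsulfonium group at C6 and the C2/C3 diol as an acetonide. LiN(SiMe3)2 forms the ylide at C6, which adds to the C1 ketone; the alkoxide then displaces the sulfide (intramolecular Corey–Chaykovsky reaction) to give epoxy acetonide A2.
- For: the epoxide is made without an oxidant, so the choice among three alkenes never arises, and no reduction/re-oxidation at C2 is needed. On both points it is stronger than the chosen route.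
- Against: A1 must carry four stereocentres (C2, C3, C4, C8) built in an open chain before the key step. The base must pick the C6 hydrogens over the methyl-ketone hydrogens and over C2–H, whose enolate would expel the acetonide oxygen. The C5 hydrogens invite elimination of the sulfonium group. Nothing obvious decides which face of the ketone is attacked, and that face fixes C1 and C6 relative to C4. A2 contains a strained trans-fused acetonide that must later be cleaved by acid beside an epoxide, leaving two secondary alcohols to tell apart.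
- Comparison: the chosen route pays with a redox pair at C2 but gets the ring in one step and sets the epoxide by a dependable hydroxyl-directed delivery.

**Alternative 2: chelation-controlled carbonyl-ene closure.** The C3–C4 bond is cut with simultaneous formation of C7=C14. The precursor is dienal A3 (C3 aldehyde, C2 p-methoxybenzyl ether, Z-configured C1=C6, trisubstituted C4=C7 carrying the C14 methyl). Me2AlCl chelates aldehyde and ether oxygen; C4 attacks C3 while a C14 hydrogen moves to oxygen, giving cyclohexenol A4.
- For: one step creates the ring, the C3 carbinol, the C4 centre and the exocyclic methylene with the C8 acetate already present. It is more convergent than the chosen route, which needs separate triflate formation and coupling, and chelation should control C2/C3 well.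
- Against: in A3 the C2 hydrogen is both α to the aldehyde and allylic, so epimerisation and alkene migration threaten. A strong Lewis acid meets an allylic acetate directly on the reacting alkene. Hydrogen could also be taken from C8 or C5. The absolute configuration must be brought in twice (C2 and C8) before the key step, and the Z-trisubstituted alkene needs its own stereoselective synthesis. Ether removal, epoxidation, oxidation and acylation still follow, so the endgame is no shorter.
- Comparison: the chosen route is weaker on convergence, but draws all ring stereochemistry from one catalytic step on two commodity chemicals.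

**Alternative 3: intramolecular Nozaki–Hiyama–Kishi closure of C1–C2.** The C1–C2 bond is cut. The precursor A5 carries a Z-configured alkenyl iodide (C1/C6) and a C2 aldehyde with the silyloxy group at C3. CrCl2 with catalytic NiCl2 gives the alkenylchromium species, which adds to the aldehyde to form cyclohexenol A6, the same compound as 19 of the chosen route.
- For: the coupling is mild and tolerates acetate and alkenes. It delivers the free C2 allylic alcohol directly, which would save the Luche reduction and the silylation/desilylation pair at C2 (steps 5, 6 and 13), and the side chain is complete before ring closure. On these points it is stronger.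
- Against: A5 has to be assembled in an open chain with C3, C4 and C8 already set and with a geometrically pure iodoalkene, which is at least as long as the nine steps that lead to 14 here. The new C2 centre depends on 1,2-induction from a non-chelating α-silyloxy aldehyde inside a ring-forming transition state, which is plausible but not assured, and that aldehyde is epimerisable.
- Comparison: since both routes meet at 19, the chosen route is preferred for its one-step catalytic entry to the ring and its cyclic stereocontrol at C2 and C3.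

Key step: step 1

Remark on the chemistry: the sense of induction of the amine catalyst in step 1 and of the sulfonamide ligand in step 11 is assigned from the accepted shielding models; if either proves reversed, the enantiomeric catalyst or ligand, equally available, is used.

## Route

Step 1
Reactants: 1 ethyl (E)-4-oxobut-2-enoate; 2 tert-butyl 3-oxopentanoate
Product: 5 ethyl (1R)-4-methyl-5-oxocyclohex-3-ene-1-carboxylate, via Michael adduct 3 (not isolated), via keto diester 4 (not isolated)
Conditions: (S)-2-[bis(3,5-bis(trifluoromethyl)phenyl)(trimethylsilyloxy)methyl]pyrrolidine (10 mol %), benzoic acid (10 mol %), toluene, 0 °C → rt; then TsOH·H2O (0.3 equiv), toluene, 80 °C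
Reagents that add atoms: none
Why: The secondary amine condenses with enal 1 to an E-configured iminium ion whose one face is covered by the diaryl(silyloxy)methyl group, and the enol of 2 adds through C3 to C4 on the open face (expected to be the Si face with the S catalyst), giving 3 after hydrolysis. Acid then enolises the ethyl ketone toward C1, which closes the ring onto the C6 aldehyde in a 6-(enolendo)-exo-trig aldol addition, and dehydration gives 4 with the C1=C6 double bond. The tert-butyl ester of 4 loses isobutene and the resulting β-keto acid loses CO2, leaving 5. The closest known reaction type is the iminium-catalysed Michael addition of β-keto esters to enals followed by acid-mediated aldol condensation and decarboxylation to 5-substituted cyclohex-2-enones. C4 is the only stereocentre that survives and it is set by the catalyst; the C3 centre of 3 and 4 is destroyed on decarboxylation. The step needs addition β to the iminium carbon, not β to the ester, which the much higher electrophilicity of the iminium ion secures. The ring size is fixed because only C1 can reach C6 in a six-membered ring. The ethyl ester survives the acid that cleaves the tert-butyl ester, and C4, being α only to an ester, should not epimerise under these conditions.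

Step 2
Reactants: 5 ethyl (1R)-4-methyl-5-oxocyclohex-3-ene-1-carboxylate
Product: 6 ethyl (1R)-4-methyl-3-[(trimethylsilyl)oxy]cyclohexa-2,4-diene-1-carboxylate
Conditions: LiN(iPr)2, THF, −78 °C; then TMSCl, −78 → 0 °C
Reagents that add atoms: chlorotrimethylsilane, C[Si](C)(C)Cl
Why: Kinetic deprotonation of the enone takes the more acidic α′-hydrogen at C3 in preference to the ester α-hydrogen at C4 and the γ-hydrogens at C5, and O-silylation gives the cross-conjugated silyl dienol ether; C4 is untouched.

Step 3
Reactants: 6 ethyl (1R)-4-methyl-3-[(trimethylsilyl)oxy]cyclohexa-2,4-diene-1-carboxylate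
Product: 8 ethyl (1R,6S)-6-hydroxy-4-methyl-5-oxocyclohex-3-ene-1-carboxylate, via silyloxy ketone 7 (not isolated)
Conditions: mCPBA, NaHCO3, CH2Cl2, −20 → 0 °C; then citric acid, MeOH, rt
Reagents that add atoms: 3-chloroperoxybenzoic acid, OOC(=O)c1cccc(Cl)c1
Why: Rubottom oxidation: the peracid epoxidises the electron-rich enol ether C2=C3 in preference to C1=C6 and from the face opposite the adjacent C4 ester; ring opening with silyl shift gives 7, which mild methanolysis desilylates. The C3 oxygen should therefore end up trans to the C4 substituent.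

Step 4
Reactants: 8 ethyl (1R,6S)-6-hydroxy-4-methyl-5-oxocyclohex-3-ene-1-carboxylate
Product: 9 ethyl (1R,6S)-6-[(tert-butyldimethylsilyl)oxy]-4-methyl-5-oxocyclohex-3-ene-1-carboxylate
Conditions: TBSCl, imidazole, DMF, rt
Reagents that add atoms: tert-butyldimethylsilyl chloride, CC(C)(C)[Si](C)(C)Cl
Why: Standard silylation of a secondary alcohol under weakly basic conditions that do not enolise the ketone or the ester.

Step 5
Reactants: 9 ethyl (1R,6S)-6-[(tert-butyldimethylsilyl)oxy]-4-methyl-5-oxocyclohex-3-ene-1-carboxylate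
Product: 10 ethyl (1R,5S,6S)-6-[(tert-butyldimethylsilyl)oxy]-5-hydroxy-4-methylcyclohex-3-ene-1-carboxylate
Conditions: NaBH4, CeCl3·7H2O, MeOH, −78 °C
Reagents that add atoms: none
Why: Luche reduction: cerium-promoted borohydride adds 1,2 to the enone along the axial path (the face of the axial C4–H), which should give the pseudo-equatorial C2 alcohol trans to the equatorial C3 silyl ether and cis to the C4 ester. The ester is not reduced at this temperature.

Step 6
Reactants: 10 ethyl (1R,5S,6S)-6-[(tert-butyldimethylsilyl)oxy]-5-hydroxy-4-methylcyclohex-3-ene-1-carboxylate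
Product: 11 ethyl (1R,5S,6S)-6-[(tert-butyldimethylsilyl)oxy]-4-methyl-5-[(triethylsilyl)oxy]cyclohex-3-ene-1-carboxylate
Conditions: TESOTf, 2,6-lutidine, CH2Cl2, −78 °C
Reagents that add atoms: triethylsilyl trifluoromethanesulfonate, CC[Si](CC)(CC)OS(=O)(=O)C(F)(F)F
Why: Silylation of the hindered allylic alcohol with a silyl triflate and a non-nucleophilic base; the triethylsilyl ether can later be removed in the presence of the tert-butyldimethylsilyl ether.

Step 7
Reactants: 11 ethyl (1R,5S,6S)-6-[(tert-butyldimethylsilyl)oxy]-4-methyl-5-[(triethylsilyl)oxy]cyclohex-3-ene-1-carboxylate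
Product: 12 (1R,5S,6S)-6-[(tert-butyldimethylsilyl)oxy]-N-methoxy-N,4-dimethyl-5-[(triethylsilyl)oxy]cyclohex-3-ene-1-carboxamide
Conditions: MeNHOMe·HCl, iPrMgCl, THF, −20 → 0 °C
Reagents that add atoms: N,O-dimethylhydroxylamine hydrochloride, Cl.CNOC
Why: Aminolysis of the ester by the magnesium amide of N,O-dimethylhydroxylamine (Weinreb amide formation); at low temperature the amide base should not deprotonate C4, so neither epimerisation nor loss of the C3 silyloxy group is expected.

Step 8
Reactants: 12 (1R,5S,6S)-6-[(tert-butyldimethylsilyl)oxy]-N-methoxy-N,4-dimethyl-5-[(triethylsilyl)oxy]cyclohex-3-ene-1-carboxamide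
Product: 13 1-[(1R,5S,6S)-6-[(tert-butyldimethylsilyl)oxy]-4-methyl-5-[(triethylsilyl)oxy]cyclohex-3-en-1-yl]ethan-1-one
Conditions: MeMgBr, THF, 0 °C
Reagents that add atoms: methylmagnesium bromide, C[Mg]Br
Why: Grignard addition to the Weinreb amide stops at the chelated tetrahedral intermediate, which releases the methyl ketone only on work-up, so no tertiary alcohol forms.

Step 9
Reactants: 13 1-[(1R,5S,6S)-6-[(tert-butyldimethylsilyl)oxy]-4-methyl-5-[(triethylsilyl)oxy]cyclohex-3-en-1-yl]ethan-1-one
Product: 14 1-[(1R,5S,6S)-6-[(tert-butyldimethylsilyl)oxy]-4-methyl-5-[(triethylsilyl)oxy]cyclohex-3-en-1-yl]ethenyl trifluoromethanesulfonate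
Conditions: KN(SiMe3)2, THF, −78 °C; then PhNTf2, −78 → 0 °C
Reagents that add atoms: N-phenylbis(trifluoromethanesulfonimide), O=S(=O)(N(c1ccccc1)S(=O)(=O)C(F)(F)F)C(F)(F)F
Why: Kinetic enolisation goes to the unhindered methyl group and O-sulfonylation gives the 2-triflyloxy-1-alkene; the enolate toward C4, which could expel the C3 silyloxy group, should not form at −78 °C.

Step 10
Reactants: 15 4-methylpent-3-en-1-ol
Product: 16 4-methylpent-3-enal
Conditions: Dess–Martin periodinane, NaHCO3, CH2Cl2, 0 °C; used at once as a solution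
Reagents that add atoms: none
Why: Buffered Dess–Martin oxidation of a primary alcohol under neutral conditions, which should not move the β,γ-double bond into conjugation.

Step 11
Reactants: 14 1-[(1R,5S,6S)-6-[(tert-butyldimethylsilyl)oxy]-4-methyl-5-[(triethylsilyl)oxy]cyclohex-3-en-1-yl]ethenyl trifluoromethanesulfonate; 16 4-methylpent-3-enal
Product: 17 (3S)-2-[(1S,5S,6S)-6-[(tert-butyldimethylsilyl)oxy]-4-methyl-5-[(triethylsilyl)oxy]cyclohex-3-en-1-yl]-6-methylhepta-1,5-dien-3-ol
Conditions: CrCl2, N-[2-(4-isopropyl-4,5-dihydrooxazol-2-yl)-6-methylphenyl]methanesulfonamide (enantiomer selected for 8S), Et3N, THF, rt; then NiCl2 (cat.), 14, 16 (excess), rt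
Reagents that add atoms: none
Why: Asymmetric Nozaki–Hiyama–Kishi reaction: zerovalent nickel formed in the flask inserts into the alkenyl C–O bond, transmetalation gives an alkenylchromium species of trivalent chromium, and this adds only to the aldehyde. The chiral sulfonamide ligand on chromium sets C8 by reagent control.

Step 12
Reactants: 17 (3S)-2-[(1S,5S,6S)-6-[(tert-butyldimethylsilyl)oxy]-4-methyl-5-[(triethylsilyl)oxy]cyclohex-3-en-1-yl]-6-methylhepta-1,5-dien-3-ol
Product: 18 (3S)-2-[(1S,5S,6S)-6-[(tert-butyldimethylsilyl)oxy]-4-methyl-5-[(triethylsilyl)oxy]cyclohex-3-en-1-yl]-6-methylhepta-1,5-dien-3-yl acetate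
Conditions: Ac2O, pyridine, 4-(dimethylamino)pyridine (cat.), CH2Cl2, 0 °C → rt
Reagents that add atoms: acetic anhydride, CC(=O)OC(C)=O
Why: Nucleophile-catalysed acetylation of the only free hydroxyl; the C–O bond at C8 is not touched, so the configuration is kept.

Step 13
Reactants: 18 (3S)-2-[(1S,5S,6S)-6-[(tert-butyldimethylsilyl)oxy]-4-methyl-5-[(triethylsilyl)oxy]cyclohex-3-en-1-yl]-6-methylhepta-1,5-dien-3-yl acetate
Product: 19 (3S)-2-[(1S,5S,6S)-6-[(tert-butyldimethylsilyl)oxy]-5-hydroxy-4-methylcyclohex-3-en-1-yl]-6-methylhepta-1,5-dien-3-yl acetate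
Conditions: pyridinium p-toluenesulfonate (cat.), MeOH, CH2Cl2, 0 °C
Reagents that add atoms: none
Why: Mild acid methanolysis cleaves the triethylsilyl ether far faster than the tert-butyldimethylsilyl ether and leaves the acetate intact.

Step 14
Reactants: 19 (3S)-2-[(1S,5S,6S)-6-[(tert-butyldimethylsilyl)oxy]-5-hydroxy-4-methylcyclohex-3-en-1-yl]-6-methylhepta-1,5-dien-3-yl acetate
Product: 20 (3S)-2-[(1R,2R,3S,4S,6S)-3-[(tert-butyldimethylsilyl)oxy]-2-hydroxy-1-methyl-7-oxabicyclo[4.1.0]heptan-4-yl]-6-methylhepta-1,5-dien-3-yl acetate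
Conditions: VO(acac)2 (5 mol %), TBHP, CH2Cl2, 0 °C → rt
Reagents that add atoms: tert-butyl hydroperoxide, CC(C)(C)OO
Why: Hydroxyl-directed epoxidation: the vanadium alkoxide of the C2 hydroxyl passes the peroxide oxygen to the same face of C1=C6, which sets C1 and C6 syn to the C2 hydroxyl and hence on the face of the C4 side chain. C7=C14 and C10=C11 have no free allylic hydroxyl and should not react.

Step 15
Reactants: 20 (3S)-2-[(1R,2R,3S,4S,6S)-3-[(tert-butyldimethylsilyl)oxy]-2-hydroxy-1-methyl-7-oxabicyclo[4.1.0]heptan-4-yl]-6-methylhepta-1,5-dien-3-yl acetate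
Product: 21 (3S)-2-[(1S,3S,4S,6S)-3-[(tert-butyldimethylsilyl)oxy]-1-methyl-2-oxo-7-oxabicyclo[4.1.0]heptan-4-yl]-6-methylhepta-1,5-dien-3-yl acetate
Conditions: Dess–Martin periodinane, NaHCO3, CH2Cl2, rt
Reagents that add atoms: none
Why: Buffered Dess–Martin oxidation of the secondary alcohol under neutral conditions that spare the epoxide, the alkenes and the C3 centre.

Step 16
Reactants: 21 (3S)-2-[(1S,3S,4S,6S)-3-[(tert-butyldimethylsilyl)oxy]-1-methyl-2-oxo-7-oxabicyclo[4.1.0]heptan-4-yl]-6-methylhepta-1,5-dien-3-yl acetate
Product: 22 (3S)-2-[(1S,3S,4S,6S)-3-hydroxy-1-methyl-2-oxo-7-oxabicyclo[4.1.0]heptan-4-yl]-6-methylhepta-1,5-dien-3-yl acetate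
Conditions: HF·pyridine, pyridine, THF, 0 °C → rt
Reagents that add atoms: none
Why: Fluoride-mediated desilylation, buffered with pyridine so that the medium is neither acidic enough to open the epoxide nor basic enough to epimerise C3.

Step 17
Reactants: 22 (3S)-2-[(1S,3S,4S,6S)-3-hydroxy-1-methyl-2-oxo-7-oxabicyclo[4.1.0]heptan-4-yl]-6-methylhepta-1,5-dien-3-yl acetate
Product: 23 (1S,3S,4S,6S)-4-[(3S)-3-acetoxy-6-methylhepta-1,5-dien-2-yl]-1-methyl-2-oxo-7-oxabicyclo[4.1.0]heptan-3-yl (2Z)-2-methylbut-2-enoate
Conditions: angelic acid, 2,4,6-trichlorobenzoyl chloride, Et3N, toluene, rt; then 22, toluene, 80 °C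
Reagents that add atoms: angelic acid [(Z)-2-methylbut-2-enoic acid], C/C=C(/C)C(=O)O
Why: Yamaguchi-type esterification through the mixed anhydride, run without a nucleophilic amine catalyst because reversible conjugate addition of such a catalyst is what turns angelates into tiglates. Acylation occurs at oxygen, so no stereocentre changes.

## Compound list

1 | ethyl (E)-4-oxobut-2-enoate | CCOC(=O)/C=C/C=O | starting material
2 | tert-butyl 3-oxopentanoate | CCC(=O)CC(=O)OC(C)(C)C | starting material
3 | 1-tert-butyl 4-ethyl (3R)-3-(2-oxoethyl)-2-propanoylbutanedioate (Michael adduct, epimers at C2) | CCOC(=O)[C@@H](C(C(=O)CC)C(=O)OC(C)(C)C)CC=O | intermediate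
4 | 1-tert-butyl 2-ethyl (2R)-5-methyl-6-oxocyclohex-4-ene-1,2-dicarboxylate (keto diester, epimers at C1) | CCOC(=O)[C@@H]1CC=C(C)C(=O)C1C(=O)OC(C)(C)C | intermediate
5 | ethyl (1R)-4-methyl-5-oxocyclohex-3-ene-1-carboxylate | CCOC(=O)[C@@H]1CC=C(C)C(=O)C1 | intermediate
6 | ethyl (1R)-4-methyl-3-[(trimethylsilyl)oxy]cyclohexa-2,4-diene-1-carboxylate | CCOC(=O)[C@@H]1CC=C(C)C(O[Si](C)(C)C)=C1 | intermediate
7 | ethyl (1R,6S)-4-methyl-5-oxo-6-[(trimethylsilyl)oxy]cyclohex-3-ene-1-carboxylate | CCOC(=O)[C@@H]1CC=C(C)C(=O)[C@H]1O[Si](C)(C)C | intermediate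
8 | ethyl (1R,6S)-6-hydroxy-4-methyl-5-oxocyclohex-3-ene-1-carboxylate | CCOC(=O)[C@@H]1CC=C(C)C(=O)[C@H]1O | intermediate
9 | ethyl (1R,6S)-6-[(tert-butyldimethylsilyl)oxy]-4-methyl-5-oxocyclohex-3-ene-1-carboxylate | CCOC(=O)[C@@H]1CC=C(C)C(=O)[C@H]1O[Si](C)(C)C(C)(C)C | intermediate
10 | ethyl (1R,5S,6S)-6-[(tert-butyldimethylsilyl)oxy]-5-hydroxy-4-methylcyclohex-3-ene-1-carboxylate | CCOC(=O)[C@@H]1CC=C(C)[C@H](O)[C@H]1O[Si](C)(C)C(C)(C)C | intermediate
11 | ethyl (1R,5S,6S)-6-[(tert-butyldimethylsilyl)oxy]-4-methyl-5-[(triethylsilyl)oxy]cyclohex-3-ene-1-carboxylate | CCOC(=O)[C@@H]1CC=C(C)[C@H](O[Si](CC)(CC)CC)[C@H]1O[Si](C)(C)C(C)(C)C | intermediate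
12 | (1R,5S,6S)-6-[(tert-butyldimethylsilyl)oxy]-N-methoxy-N,4-dimethyl-5-[(triethylsilyl)oxy]cyclohex-3-ene-1-carboxamide | CON(C)C(=O)[C@@H]1CC=C(C)[C@H](O[Si](CC)(CC)CC)[C@H]1O[Si](C)(C)C(C)(C)C | intermediate
13 | 1-[(1R,5S,6S)-6-[(tert-butyldimethylsilyl)oxy]-4-methyl-5-[(triethylsilyl)oxy]cyclohex-3-en-1-yl]ethan-1-one | CC(=O)[C@@H]1CC=C(C)[C@H](O[Si](CC)(CC)CC)[C@H]1O[Si](C)(C)C(C)(C)C | intermediate
14 | 1-[(1R,5S,6S)-6-[(tert-butyldimethylsilyl)oxy]-4-methyl-5-[(triethylsilyl)oxy]cyclohex-3-en-1-yl]ethenyl trifluoromethanesulfonate | C=C(OS(=O)(=O)C(F)(F)F)[C@@H]1CC=C(C)[C@H](O[Si](CC)(CC)CC)[C@H]1O[Si](C)(C)C(C)(C)C | intermediate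
15 | 4-methylpent-3-en-1-ol | CC(C)=CCCO | starting material
16 | 4-methylpent-3-enal | CC(C)=CCC=O | intermediate
17 | (3S)-2-[(1S,5S,6S)-6-[(tert-butyldimethylsilyl)oxy]-4-methyl-5-[(triethylsilyl)oxy]cyclohex-3-en-1-yl]-6-methylhepta-1,5-dien-3-ol | C=C([C@H](CC=C(C)C)O)[C@@H]1CC=C(C)[C@H](O[Si](CC)(CC)CC)[C@H]1O[Si](C)(C)C(C)(C)C | intermediate
18 | (3S)-2-[(1S,5S,6S)-6-[(tert-butyldimethylsilyl)oxy]-4-methyl-5-[(triethylsilyl)oxy]cyclohex-3-en-1-yl]-6-methylhepta-1,5-dien-3-yl acetate | C=C([C@H](CC=C(C)C)OC(C)=O)[C@@H]1CC=C(C)[C@H](O[Si](CC)(CC)CC)[C@H]1O[Si](C)(C)C(C)(C)C | intermediate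
19 | (3S)-2-[(1S,5S,6S)-6-[(tert-butyldimethylsilyl)oxy]-5-hydroxy-4-methylcyclohex-3-en-1-yl]-6-methylhepta-1,5-dien-3-yl acetate | C=C([C@H](CC=C(C)C)OC(C)=O)[C@@H]1CC=C(C)[C@H](O)[C@H]1O[Si](C)(C)C(C)(C)C | intermediate
20 | (3S)-2-[(1R,2R,3S,4S,6S)-3-[(tert-butyldimethylsilyl)oxy]-2-hydroxy-1-methyl-7-oxabicyclo[4.1.0]heptan-4-yl]-6-methylhepta-1,5-dien-3-yl acetate | C=C([C@H](CC=C(C)C)OC(C)=O)[C@@H]1C[C@@H]2O[C@]2(C)[C@H](O)[C@H]1O[Si](C)(C)C(C)(C)C | intermediate
21 | (3S)-2-[(1S,3S,4S,6S)-3-[(tert-butyldimethylsilyl)oxy]-1-methyl-2-oxo-7-oxabicyclo[4.1.0]heptan-4-yl]-6-methylhepta-1,5-dien-3-yl acetate | C=C([C@H](CC=C(C)C)OC(C)=O)[C@@H]1C[C@@H]2O[C@]2(C)C(=O)[C@H]1O[Si](C)(C)C(C)(C)C | intermediate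
22 | (3S)-2-[(1S,3S,4S,6S)-3-hydroxy-1-methyl-2-oxo-7-oxabicyclo[4.1.0]heptan-4-yl]-6-methylhepta-1,5-dien-3-yl acetate | C=C([C@H](CC=C(C)C)OC(C)=O)[C@@H]1C[C@@H]2O[C@]2(C)C(=O)[C@H]1O | intermediate
23 | (1S,3S,4S,6S)-4-[(3S)-3-acetoxy-6-methylhepta-1,5-dien-2-yl]-1-methyl-2-oxo-7-oxabicyclo[4.1.0]heptan-3-yl (2Z)-2-methylbut-2-enoate | C=C([C@H](CC=C(C)C)OC(C)=O)[C@@H]1C[C@@H]2O[C@]2(C)C(=O)[C@H]1OC(=O)/C(C)=C\C | target

## Step count and least certain steps

Total: 17 steps. Longest linear sequence: 16 steps (steps 1–9 and 11–17); step 10 prepares the aldehyde.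

**Step 1 (key step).** The most likely failure is erosion of enantiomeric purity. The Michael addition is reversible before ring closure and an uncatalysed background addition to the very electrophilic enal can compete; the enal may also oligomerise. Fallback, from a new starting material back to 5: Birch reduction (Li, NH3, tert-butanol) of 3-methoxy-4-methylbenzoic acid F1 gives 3-methoxy-4-methylcyclohexa-2,5-diene-1-carboxylic acid F2. Aqueous acid hydrolyses the enol ether and moves the alkene into conjugation, giving racemic 4-methyl-5-oxocyclohex-3-ene-1-carboxylic acid F3. Resolution through the salt with one enantiomer of 1-phenylethylamine gives (1R)-4-methyl-5-oxocyclohex-3-ene-1-carboxylic acid F4, and acid-catalysed esterification with ethanol returns 5.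

**Step 11.** Two processes threaten: insufficient facial selectivity at C8, because the ligand has to override whatever bias the hindered ring exerts, and base-induced migration of the double bond of 16 into conjugation before it is consumed. Fallback, from 13 back to 17: condensation of 13 with 2,4,6-triisopropylbenzenesulfonyl hydrazide gives the hydrazone F7. Shapiro reaction (n-BuLi, THF, −78 → 0 °C) forms the 2-lithioalkene, which after transmetalation with CeCl3 adds to 16 and gives 17 mixed with its C8 epimer F8. Dess–Martin oxidation of the mixture gives the enone 2-[(1S,5S,6S)-6-[(tert-butyldimethylsilyl)oxy]-4-methyl-5-[(triethylsilyl)oxy]cyclohex-3-en-1-yl]-6-methylhepta-1,5-dien-3-one F9. Corey–Bakshi–Shibata reduction with (R)-1-methyl-3,3-diphenyltetrahydro-1H,3H-pyrrolo[1,2-c][1,3,2]oxazaborole and catecholborane, with the alkenyl group as the large substituent, returns 17.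

**Step 5.** The risk is poor facial selectivity of hydride delivery: if the conformer with axial C3 silyloxy and C4 ester groups reacts, attack anti to the silyloxy group gives the C2 epimer, and the later epoxide would then form on the wrong face. Fallback, from the C2 epimer back to 10: the epimer ethyl (1R,5R,6S)-6-[(tert-butyldimethylsilyl)oxy]-5-hydroxy-4-methylcyclohex-3-ene-1-carboxylate F5 is inverted by a Mitsunobu reaction (4-nitrobenzoic acid, PPh3, diisopropyl azodicarboxylate) to the ester ethyl (1R,5S,6S)-6-[(tert-butyldimethylsilyl)oxy]-4-methyl-5-[(4-nitrobenzoyl)oxy]cyclohex-3-ene-1-carboxylate F6. Ethanolysis (K2CO3, EtOH) then gives 10.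

**Step 3.** The risk is incomplete facial selectivity of the peracid on the nearly flat diene, giving some cis hydroxy ketone. Fallback, from 5 directly to 8 with no new intermediate: the potassium enolate of 5 (KN(SiMe3)2, THF, −78 °C) is hydroxylated with the enantiomer of (camphorsulfonyl)oxaziridine whose preference matches attack anti to the C4 ester. Reagent control then reinforces substrate control.

**Step 17.** The risks are isomerisation of the angeloyl unit to the tigloyl unit during activation and slow acylation of the hindered hydroxyl, with time for epimerisation at C3. Fallback, from 22 back to 23: esterification of 22 with 2-[bis(2,2,2-trifluoroethoxy)phosphoryl]propanoic acid (dicyclohexylcarbodiimide, 4-(dimethylamino)pyridine) gives the phosphonate ester F12. Still–Gennari olefination with acetaldehyde (KN(SiMe3)2, 18-crown-6, THF, −78 °C) builds the Z-configured double bond on the molecule and gives 23.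

**Step 16.** The risk is opening of the epoxide by fluoride or acid, or base-induced change at C3, while the silyl ether next to the ketone is cleaved. Fallback, from 20 back to 23: desilylation of 20 with Bu4NF buffered with acetic acid, before the ketone exists, gives the diol (3S)-2-[(1R,2R,3S,4S,6S)-2,3-dihydroxy-1-methyl-7-oxabicyclo[4.1.0]heptan-4-yl]-6-methylhepta-1,5-dien-3-yl acetate F10. Mixed-anhydride angeloylation is expected at the C3 hydroxyl, because the C2 hydroxyl is shielded by the fully substituted C1, and gives the mono-angelate F11. Dess–Martin oxidation of the remaining C2 hydroxyl gives 23.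

## Further compounds

F1 | step 1 | 3-methoxy-4-methylbenzoic acid | COc1cc(ccc1C)C(=O)O
F2 | step 1 | 3-methoxy-4-methylcyclohexa-2,5-diene-1-carboxylic acid | COC1=CC(C=CC1C)C(=O)O
F3 | step 1 | racemic 4-methyl-5-oxocyclohex-3-ene-1-carboxylic acid | CC1=CCC(CC1=O)C(=O)O
F4 | step 1 | (1R)-4-methyl-5-oxocyclohex-3-ene-1-carboxylic acid | CC1=CC[C@@H](C(=O)O)CC1=O
F0 | step 3 | none | none
F5 | step 5 | ethyl (1R,5R,6S)-6-[(tert-butyldimethylsilyl)oxy]-5-hydroxy-4-methylcyclohex-3-ene-1-carboxylate | CCOC(=O)[C@@H]1CC=C(C)[C@@H](O)[C@H]1O[Si](C)(C)C(C)(C)C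
F6 | step 5 | ethyl (1R,5S,6S)-6-[(tert-butyldimethylsilyl)oxy]-4-methyl-5-[(4-nitrobenzoyl)oxy]cyclohex-3-ene-1-carboxylate | CCOC(=O)[C@@H]1CC=C(C)[C@H](OC(=O)c2ccc(cc2)[N+](=O)[O-])[C@H]1O[Si](C)(C)C(C)(C)C
F7 | step 11 | 2,4,6-triisopropylbenzenesulfonyl hydrazone of 13 (E) | C/C(=N\NS(=O)(=O)c1c(C(C)C)cc(C(C)C)cc1C(C)C)[C@@H]2CC=C(C)[C@H](O[Si](CC)(CC)CC)[C@H]2O[Si](C)(C)C(C)(C)C
F8 | step 11 | (3R)-2-[(1S,5S,6S)-6-[(tert-butyldimethylsilyl)oxy]-4-methyl-5-[(triethylsilyl)oxy]cyclohex-3-en-1-yl]-6-methylhepta-1,5-dien-3-ol | C=C([C@@H](CC=C(C)C)O)[C@@H]1CC=C(C)[C@H](O[Si](CC)(CC)CC)[C@H]1O[Si](C)(C)C(C)(C)C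
F9 | step 11 | 2-[(1S,5S,6S)-6-[(tert-butyldimethylsilyl)oxy]-4-methyl-5-[(triethylsilyl)oxy]cyclohex-3-en-1-yl]-6-methylhepta-1,5-dien-3-one | C=C(C(=O)CC=C(C)C)[C@@H]1CC=C(C)[C@H](O[Si](CC)(CC)CC)[C@H]1O[Si](C)(C)C(C)(C)C
F10 | step 16 | (3S)-2-[(1R,2R,3S,4S,6S)-2,3-dihydroxy-1-methyl-7-oxabicyclo[4.1.0]heptan-4-yl]-6-methylhepta-1,5-dien-3-yl acetate | C=C([C@H](CC=C(C)C)OC(C)=O)[C@@H]1C[C@@H]2O[C@]2(C)[C@H](O)[C@H]1O
F11 | step 16 | (1R,2R,3S,4S,6S)-4-[(3S)-3-acetoxy-6-methylhepta-1,5-dien-2-yl]-2-hydroxy-1-methyl-7-oxabicyclo[4.1.0]heptan-3-yl (2Z)-2-methylbut-2-enoate | C=C([C@H](CC=C(C)C)OC(C)=O)[C@@H]1C[C@@H]2O[C@]2(C)[C@H](O)[C@H]1OC(=O)/C(C)=C\C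
F12 | step 17 | (1S,3S,4S,6S)-4-[(3S)-3-acetoxy-6-methylhepta-1,5-dien-2-yl]-1-methyl-2-oxo-7-oxabicyclo[4.1.0]heptan-3-yl 2-[bis(2,2,2-trifluoroethoxy)phosphoryl]propanoate | C=C([C@H](CC=C(C)C)OC(C)=O)[C@@H]1C[C@@H]2O[C@]2(C)C(=O)[C@H]1OC(=O)C(C)P(=O)(OCC(F)(F)F)OCC(F)(F)F
A1 | alternative 1 | acyclic keto sulfonium salt (C1 methyl ketone, C2/C3 trans-acetonide, diphenylsulfonium at C6, tetrafluoroborate) | C=C([C@H](CC=C(C)C)OC(C)=O)[C@H](CC[S+](c2ccccc2)c3ccccc3)[C@@H]1OC(C)(C)O[C@H]1C(C)=O.F[B-](F)(F)F
A2 | alternative 1 | epoxy acetonide (ring and C1–C6 epoxide closed, C2/C3 diol as acetonide) | C=C([C@H](CC=C(C)C)OC(C)=O)[C@@H]1C[C@@H]2O[C@]2(C)[C@@H]3OC(C)(C)O[C@@H]13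
A3 | alternative 2 | acyclic dienal (C3 aldehyde, C2 p-methoxybenzyl ether, Z-C1=C6, E-C4=C7) | O=C[C@@H](OCc1ccc(OC)cc1)/C(C)=C\C/C=C(\C)[C@H](CC=C(C)C)OC(C)=O
A4 | alternative 2 | cyclohexenol (C2 p-methoxybenzyl ether, C3 hydroxyl) | C=C([C@H](CC=C(C)C)OC(C)=O)[C@@H]1CC=C(C)[C@H](OCc2ccc(OC)cc2)[C@H]1O
A5 | alternative 3 | acyclic iodo aldehyde (Z-alkenyl iodide at C1/C6, C2 aldehyde, C3 tert-butyldimethylsilyl ether) | C=C([C@H](CC=C(C)C)OC(C)=O)[C@H](C/C=C(/C)I)[C@H](O[Si](C)(C)C(C)(C)C)C=O
A6 | alternative 3 | cyclohexenol (C2 hydroxyl, C3 tert-butyldimethylsilyl ether; identical with 19) | C=C([C@H](CC=C(C)C)OC(C)=O)[C@@H]1CC=C(C)[C@H](O)[C@H]1O[Si](C)(C)C(C)(C)C
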